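Everything rests on one disconnection: ring A of the cis-decalin is opened at C1–C2 and C5–C10, and both bonds are re-formed together by an intramolecular Diels–Alder reaction. An isopropenyl ketone (C1=C10, carbonyl C9) adds to a 2-silyloxy-3-carbomethoxy diene (C2–C5) tied to it through C6–C8, closing rings A and B and setting C5 and C10 at once. The step exploits two features: H-5 and the C10 methyl share one face of the ring fusion next to a ketone-level C9, and C3=O sits beside C4 carrying the oxidised carbon C18, a β-keto ester pattern. The precursor is an achiral open-chain trienone; a chiral oxazaborolidinium catalyst selects the enantiomer.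

Key step: step 6

Remarks
- Numbering: labdane numbering of the target is used for all bicyclic compounds. Ring A = C1–C5 and C10; ring B = C5–C10; C17 = methylidene carbon on C8; C11–C16 = side chain (C15 carboxyl, C16 methyl on C13); C18 = oxygen-bearing carbon on C4; C19 = methyl on C4; C20 = methyl on C10. The face of C20 is called β. In the target H-5, C19 and C11 are β and C18 is α. The SMILES strings are definitive.
- Catalyst: the oxazaborolidinium enantiomer that steers the diene to the enone face leading to (4aS,8aS)-9 is chosen by trial. The two mirror-image catalysts are equally available.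
- Design of the precursor: the isopropenyl ketone is unmasked last, from a Weinreb amide. A free enone would add amine or keto ester under Knoevenagel conditions and would be silylated alongside the acetyl group. A triisopropylsilyl dienol ether is used because it should withstand the strongly acidic catalyst and steps 7–10.
- Design after the key step: C9 is set by delivering carbon, not hydrogen, to the exposed β face of a C8=C9 alkene. Hydrogen delivery, or equilibration next to a C8 ketone, is expected to place the side chain trans to C20 in this cis-decalin. The 13Z geometry is brought in with (Z)-3-iodobut-2-enoic acid rather than made by ketone olefination.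

Step 1
Reactants: 1 δ-valerolactone
Product: 2 5-hydroxy-N-methoxy-N-methylpentanamide
Conditions: MeNH(OMe)·HCl, i-PrMgCl, THF, −20 → 0 °C
Reagents that add atoms: N,O-dimethylhydroxylamine hydrochloride, CNOC.Cl
Why: Weinreb aminolysis: the chloromagnesium amide made in the flask opens the lactone by acyl substitution, and the resulting N-methoxy-N-methyl amide is inert to further attack.

Step 2
Reactants: 2 5-hydroxy-N-methoxy-N-methylpentanamide
Product: 3 N-methoxy-N-methyl-5-oxopentanamide
Conditions: Dess–Martin periodinane, CH2Cl2, 0 °C → rt
Reagents that add atoms: none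
Why: Dess–Martin oxidation takes the primary alcohol to the aldehyde under neutral conditions without over-oxidation and forestalls relactonisation of 2.

Step 3
Reactants: 3 N-methoxy-N-methyl-5-oxopentanamide; 4 methyl acetoacetate
Product: 5 methyl (2Z)-2-acetyl-7-[methoxy(methyl)amino]-7-oxohept-2-enoate
Conditions: piperidine (10 mol %), AcOH (10 mol %), 4 Å MS, CH2Cl2, −10 → 0 °C; (Z)-isomer isolated on silica; (E)-isomer re-equilibrated under the same catalysts and recycled
Reagents that add atoms: none
Why: Knoevenagel condensation of an unbranched aldehyde with a β-keto ester at low temperature (to suppress the bis-adduct) forms no stereocentre, and the (Z)-geometry (chain cis to CO2Me), needed to place the tether on the outer terminus of the later diene, is secured by separation and recycling of the readily equilibrated (E)-isomer.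

Step 4
Reactants: 5 methyl (2Z)-2-acetyl-7-[methoxy(methyl)amino]-7-oxohept-2-enoate
Product: 6 methyl (2Z)-7-[methoxy(methyl)amino]-7-oxo-2-{1-[(triisopropylsilyl)oxy]ethenyl}hept-2-enoate
Conditions: TIPSOTf, Et3N, CH2Cl2, −78 → 0 °C
Reagents that add atoms: triisopropylsilyl trifluoromethanesulfonate, CC(C)[Si](C(C)C)(C(C)C)OS(=O)(=O)C(F)(F)F
Why: Soft enolisation (silyl triflate and tertiary amine) of the acetyl group gives the cross-conjugated 2-silyloxydiene with the C=C geometry untouched, the Weinreb amide being too weakly acidic to enolise under these conditions.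

Step 5
Reactants: 6 methyl (2Z)-7-[methoxy(methyl)amino]-7-oxo-2-{1-[(triisopropylsilyl)oxy]ethenyl}hept-2-enoate; 7 isopropenylmagnesium bromide
Product: 8 methyl (2Z)-8-methyl-7-oxo-2-{1-[(triisopropylsilyl)oxy]ethenyl}nona-2,8-dienoate
Conditions: THF, −40 → −10 °C; cold aq. NH4Cl; product kept below 0 °C and used at once
Reagents that add atoms: none
Why: Weinreb ketone synthesis: the Grignard reagent adds once to the N-methoxy amide, which is more reactive than the hindered α-branched enoate, and the magnesium chelate keeps the enone masked until the cold quench, so that the dienophile never meets amines, silylating agents or prolonged warmth.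

Step 6
Reactants: 8 methyl (2Z)-8-methyl-7-oxo-2-{1-[(triisopropylsilyl)oxy]ethenyl}nona-2,8-dienoate
Product: 9 methyl (4aS,8aS)-4a-methyl-5-oxo-2-[(triisopropylsilyl)oxy]-3,4,4a,5,6,7,8,8a-octahydronaphthalene-1-carboxylate
Conditions: o-tolyl-CBS oxazaborolidine (20 mol %, enantiomer as required for (4aS,8aS)-9), Tf2NH (17 mol %), CH2Cl2, −78 → −40 °C; Et3N quench
Reagents that add atoms: none
Why: The triflimide-activated oxazaborolidine binds the C9 carbonyl and lowers the LUMO of the C1=C10 alkene, which adds suprafacially across the electron-rich C2–C5 silyloxydiene in a concerted, asynchronous [4+2] process that forms C1–C2 and C5–C10. The closest known reactions are Lewis acid–promoted intramolecular Diels–Alder reactions of 1,7,9-decatrien-3-ones and oxazaborolidinium-catalysed cycloadditions of acyclic enones with 2-silyloxydienes. Ring A closes as the new six-membered cyclohexene of the cycloaddition through both new bonds, and ring B closes as the six-membered tether ring (C5–C6–C7–C8–C9–C10) through the C5–C10 bond. The cis relationship of C5 and C10 follows from the transition state with the catalyst-bound tether carbonyl endo over the diene and C20 exo, the (Z)-alkylidene holding the tether on the outer diene terminus; the absolute configuration of both centres follows from the catalyst, whose aryl group screens one face of the coordinated enone. The step needs cis over trans fusion and one enantioface, which the four-atom tether with its carbonyl next to the dienophile and coordination at C9 secure, while the tether fixes the regiochemistry.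

Step 7
Reactants: 9 methyl (4aS,8aS)-4a-methyl-5-oxo-2-[(triisopropylsilyl)oxy]-3,4,4a,5,6,7,8,8a-octahydronaphthalene-1-carboxylate
Product: 12 8-methylidene-9-ketone (ring A as in 9), via Mannich base 10 (not isolated), via methiodide 11 (not isolated)
Conditions: LiN(SiMe3)2, THF, −78 °C; CH2=NMe2+ I−, −78 → 0 °C; then MeI, rt; volatiles removed; then DBU, CH2Cl2, rt
Reagents that add atoms: Eschenmoser's salt (N,N-dimethylmethyleneiminium iodide), C=[N+](C)C.[I-]
Why: Eschenmoser methylenation: C8 is the only enolisable position of the C9 ketone (C10 is quaternary, and the ring A enol ether is a poor nucleophile and a weak acid), so Mannich reaction, N-methylation and E1cB loss of trimethylamine give the 8-methylidene ketone.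

Step 8
Reactants: 12 8-methylidene-9-ketone
Product: 13 9-hydroxy-8(17)-ene (secondary allylic alcohol, either C9 epimer)
Conditions: NaBH4, CeCl3·7H2O, MeOH–THF, −78 → −40 °C
Reagents that add atoms: none
Why: Luche reduction delivers hydride 1,2 to the enone and spares the ester and the silyl enol ether, and the new C9 carbinol centre needs no control because it is erased in step 9.

Step 9
Reactants: 13 9-hydroxy-8(17)-ene
Product: 14 17-hydroxy-8-ene (primary allylic alcohol, C8=C9 in ring B)
Conditions: Ph3SiOReO3 (3 mol %), Et2O, 0 °C → rt
Reagents that add atoms: none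
Why: Perrhenate-catalysed 1,3-transposition of an allylic alcohol ([3,3] shift of the perrhenate ester), drawn to the primary alcohol by the gain of a trisubstituted ring alkene and the relief of the crowded neopentyl carbinol.

Step 10
Reactants: 14 17-hydroxy-8-ene; 15 triethyl orthoacetate
Product: 17 ethyl 8(17)-en-12-oate with CH2CO2Et on the β face of C9 (ring A as in 9), via ketene acetal 16 (not isolated)
Conditions: MeC(OEt)3 (as solvent), EtCO2H (cat.), 140 °C, EtOH distilled off
Reagents that add atoms: none
Why: Johnson–Claisen rearrangement: the ketene acetal formed by orthoester exchange undergoes a chair-like [3,3] shift that makes C9–C11 and the C8=C17 methylidene together, and C9 is set by bond formation on the β face, anti to the C1–C10 bond, which stands pseudoaxial on the α face because allylic strain with the C4 ester keeps C6 pseudoaxial on ring A, so that C11 ends cis to C20.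

Step 11
Reactants: 17 ethyl 8(17)-en-12-oate
Product: 18 3-oxo diester with C19 methyl β and CO2Me (C18) α on C4
Conditions: TBAF, MeI, THF, −20 → 0 °C
Reagents that add atoms: iodomethane, CI
Why: Fluoride cleaves the silyl enol ether to the ammonium enolate of the β-keto ester, which is C-methylated by iodomethane (fluoride-promoted enolate alkylation), and the quaternary C4 is set by entry of the electrophile on the convex β face, syn to H-5 and anti to the pseudoaxial C5–C6 bond, the α face being covered by ring B, as in electrophilic attack at C4 of A/B-cis 3-keto steroids.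

Step 12
Reactants: 18 3-oxo diester
Product: 19 3,12,18-triol (C3 carbinol as either epimer)
Conditions: LiAlH4, THF, 0 → 40 °C; Fieser work-up
Reagents that add atoms: none
Why: Exhaustive LiAlH4 reduction of both esters and of the hindered ketone, in which the C3 carbinol centre is of no consequence since C3 returns to the ketone in step 15.

Step 13
Reactants: 19 3,12,18-triol
Product: 20 12-iodo-3,18-diol
Conditions: PPh3, imidazole and I2 premixed in CH2Cl2, then 19, −20 → 0 °C
Reagents that add atoms: iodine, II
Why: Appel-type iodination: the displacement is SN2, so only the unhindered C12 alkoxyphosphonium ion is converted, the neopentyl C18 and the secondary C3 hydroxyls returning on work-up, and premixing leaves no free iodine for iodoetherification of the methylidene group.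

Step 14
Reactants: 20 12-iodo-3,18-diol
Product: 21 18-acetoxy-12-iodo-3-ol
Conditions: AcCl, 2,4,6-collidine, CH2Cl2, −78 °C
Reagents that add atoms: acetyl chloride, CC(=O)Cl
Why: Acetyl chloride with 2,4,6-collidine at low temperature acylates a primary hydroxyl in preference to a secondary one, here one flanked by the quaternary C4.

Step 15
Reactants: 21 18-acetoxy-12-iodo-3-ol
Product: 22 18-acetoxy-12-iodo-3-ketone
Conditions: Dess–Martin periodinane, CH2Cl2, 0 °C → rt
Reagents that add atoms: none
Why: Dess–Martin oxidation of the secondary alcohol under neutral conditions leaves acetate, iodide and alkene alone, and the β-acetoxy ketone cannot eliminate or epimerise because C4 is quaternary.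

Step 16
Reactants: 23 but-2-ynoic acid
Product: 24 (2Z)-3-iodobut-2-enoic acid
Conditions: NaI, AcOH, 110 °C
Reagents that add atoms: sodium iodide, [Na+].[I-]
Why: Conjugate addition of iodide to the ynoic acid followed by anti protonation (hydroiodination) gives the (Z)-β-iodo acid, with iodine cis to the carboxyl group.

Step 17
Reactants: 24 (2Z)-3-iodobut-2-enoic acid
Product: 25 tert-butyldimethylsilyl (2Z)-3-iodobut-2-enoate
Conditions: TBSCl, imidazole, CH2Cl2, 0 °C → rt; filtered, concentrated, used crude
Reagents that add atoms: tert-butyldimethylsilyl chloride, CC(C)(C)[Si](C)(C)Cl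
Why: Silyl ester formation masks the acidic proton, which would destroy the organozinc reagent of step 18, as a group that mild aqueous acid removes.

Step 18
Reactants: 22 18-acetoxy-12-iodo-3-ketone; 25 tert-butyldimethylsilyl (2Z)-3-iodobut-2-enoate
Product: 28 target acid CNP0243698.1, via organozinc iodide 26 (not isolated), via silyl ester 27 (not isolated)
Conditions: Zn dust (activated), LiCl, THF, 35 °C; then 25, PdCl2(PPh3)2 (5 mol %), TMEDA, THF, rt → 40 °C; then AcOH–THF–H2O (3:1:1), rt
Reagents that add atoms: none
Why: Negishi coupling: zinc inserts into the primary C–I bond without touching ketone or acetate, palladium-catalysed coupling with the alkenyl iodide forms C12–C13 with retention of the alkene geometry (TMEDA suppresses Z to E leakage) so that C12 ends cis to C15, and aqueous acetic acid then cleaves the silyl ester but not the acetate.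

Compound list
1 | δ-valerolactone | O=C1CCCCO1 | starting material
2 | 5-hydroxy-N-methoxy-N-methylpentanamide | CON(C)C(=O)CCCCO | intermediate
3 | N-methoxy-N-methyl-5-oxopentanamide | CON(C)C(=O)CCCC=O | intermediate
4 | methyl acetoacetate | COC(=O)CC(C)=O | starting material
5 | methyl (2Z)-2-acetyl-7-[methoxy(methyl)amino]-7-oxohept-2-enoate | CON(C)C(=O)CCC/C=C(\C(=O)OC)C(C)=O | intermediate
6 | methyl (2Z)-7-[methoxy(methyl)amino]-7-oxo-2-{1-[(triisopropylsilyl)oxy]ethenyl}hept-2-enoate | CON(C)C(=O)CCC/C=C(\C(=O)OC)C(=C)O[Si](C(C)C)(C(C)C)C(C)C | intermediate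
7 | isopropenylmagnesium bromide | C=C(C)[Mg]Br | starting material
8 | methyl (2Z)-8-methyl-7-oxo-2-{1-[(triisopropylsilyl)oxy]ethenyl}nona-2,8-dienoate (the 2-methyl-1,7,9-decatrien-3-one precursor) | C=C(C)C(=O)CCC/C=C(\C(=O)OC)C(=C)O[Si](C(C)C)(C(C)C)C(C)C | intermediate
9 | methyl (4aS,8aS)-4a-methyl-5-oxo-2-[(triisopropylsilyl)oxy]-3,4,4a,5,6,7,8,8a-octahydronaphthalene-1-carboxylate (cis-fused, H-5 and C20 β, C9 ketone, C3 silyl enol ether, C4 CO2Me) | C1CC[C@H]2[C@](C)(CCC(O[Si](C(C)C)(C(C)C)C(C)C)=C2C(=O)OC)C1=O | intermediate
10 | Mannich base: 9 with a (dimethylamino)methyl group on C8 (either C8 epimer) | CN(C)CC1CC[C@H]2[C@](C)(CCC(O[Si](C(C)C)(C(C)C)C(C)C)=C2C(=O)OC)C1=O | intermediate (not isolated)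
11 | methiodide of 10 (trimethylammonium iodide) | C[N+](C)(C)CC1CC[C@H]2[C@](C)(CCC(O[Si](C(C)C)(C(C)C)C(C)C)=C2C(=O)OC)C1=O.[I-] | intermediate (not isolated)
12 | 8-methylidene-9-ketone: 9 with C17H2=C8 | C=C1CC[C@H]2[C@](C)(CCC(O[Si](C(C)C)(C(C)C)C(C)C)=C2C(=O)OC)C1=O | intermediate
13 | 9-hydroxy-8(17)-ene: secondary allylic alcohol from 12 (either C9 epimer) | C=C1CC[C@H]2[C@](C)(CCC(O[Si](C(C)C)(C(C)C)C(C)C)=C2C(=O)OC)C1O | intermediate
14 | 17-hydroxy-8-ene: C8=C9 in ring B, CH2OH on C8, ring A as in 9; methyl (4aR,8aS)-6-(hydroxymethyl)-4a-methyl-2-[(triisopropylsilyl)oxy]-3,4,4a,7,8,8a-hexahydronaphthalene-1-carboxylate | OCC1CC[C@H]2[C@](C)(CCC(O[Si](C(C)C)(C(C)C)C(C)C)=C2C(=O)OC)C=1 | intermediate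
15 | triethyl orthoacetate | CCOC(C)(OCC)OCC | starting material
16 | ketene acetal: 1-ethoxyvinyl ether of 14 | C=C(OCC)OCC1CC[C@H]2[C@](C)(CCC(O[Si](C(C)C)(C(C)C)C(C)C)=C2C(=O)OC)C=1 | intermediate (not isolated)
17 | ethyl 8(17)-en-12-oate: C9 bears CH2CO2Et on the β face (H-9 α), C8=C17H2, ring A as in 9 | C=C1CC[C@H]2[C@](C)(CCC(O[Si](C(C)C)(C(C)C)C(C)C)=C2C(=O)OC)[C@H]1CC(=O)OCC | intermediate
18 | 3-oxo diester: C4 bears CH3 (C19, β) and CO2Me (C18, α), ring B as in 17 | C=C1CC[C@H]2[C@](C)(CCC(=O)[C@@]2(C)C(=O)OC)[C@H]1CC(=O)OCC | intermediate
19 | 3,12,18-triol with 8(17)-ene (C3 carbinol as either epimer) | C=C1CC[C@H]2[C@](C)(CCC(O)[C@@]2(C)CO)[C@H]1CCO | intermediate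
20 | 12-iodo-3,18-diol | C=C1CC[C@H]2[C@](C)(CCC(O)[C@@]2(C)CO)[C@H]1CCI | intermediate
21 | 18-acetoxy-12-iodo-3-ol | C=C1CC[C@H]2[C@](C)(CCC(O)[C@@]2(C)COC(C)=O)[C@H]1CCI | intermediate
22 | 18-acetoxy-12-iodo-3-ketone | C=C1CC[C@H]2[C@](C)(CCC(=O)[C@@]2(C)COC(C)=O)[C@H]1CCI | intermediate
23 | but-2-ynoic acid | CC#CC(=O)O | starting material
24 | (2Z)-3-iodobut-2-enoic acid | C/C(I)=C/C(=O)O | intermediate
25 | tert-butyldimethylsilyl (2Z)-3-iodobut-2-enoate | C/C(I)=C/C(=O)O[Si](C)(C)C(C)(C)C | intermediate
26 | organozinc iodide from 22 (C12–ZnI) | C=C1CC[C@H]2[C@](C)(CCC(=O)[C@@]2(C)COC(C)=O)[C@H]1CC[Zn]I | intermediate (not isolated)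
27 | tert-butyldimethylsilyl ester of the target acid | C=C1CC[C@H]2[C@](C)(CCC(=O)[C@@]2(C)COC(C)=O)[C@H]1CC/C(C)=C\C(=O)O[Si](C)(C)C(C)(C)C | intermediate (not isolated)
28 | (2Z)-5-[(1S,4aS,5R,8aR)-5-(acetoxymethyl)-5,8a-dimethyl-2-methylidene-6-oxodecahydronaphthalen-1-yl]-3-methylpent-2-enoic acid (CNP0243698.1) | C=C1CC[C@H]2[C@](C)(CCC(=O)[C@@]2(C)COC(C)=O)[C@H]1CC/C(C)=C\C(=O)O | target

Total step count: 18. Longest linear sequence: 16 (steps 1–15 and 18). Steps 16 and 17 prepare the coupling partner 25.

Steps most likely to fail

Step 6. The trienone may cyclise without the catalyst, or the catalyst may discriminate poorly between the faces of the α-methyl enone; either erodes enantiomeric purity. Protodesilylation of the dienol ether by the strong acid is a further loss. Fallback: setting out from 8, the cyclisation is run with the achiral Lewis acid Me2AlCl (CH2Cl2, −78 → −40 °C), which should give the racemic cis-fused adduct F1 through the same carbonyl-endo transition state. The enantiomers are then separated by preparative chromatography on a chiral stationary phase (amylose tris(3,5-dimethylphenylcarbamate), supercritical CO2–i-PrOH), which returns to the route at 9.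

Step 11. The C20 methyl is syn-axial to the incoming electrophile in the preferred half-chair of ring A, so facial selectivity at the C4 enolate may be poor or reversed (methyl entering on the α face).

Step 10. Carbon may be delivered to the α face of C9 if the conformational bias of the ring B alkene is weaker than assumed, or the silyl enol ether may be lost thermally before the sigmatropic shift. Fallback: the order of events at C9 is reversed, so that hydrogen, not carbon, is delivered to whichever face is exposed. Setting out from 9, KN(SiMe3)2 and PhNTf2 (THF, −78 °C) give the C9 enol triflate F2. Pd(PPh3)4-catalysed coupling with the Reformatsky reagent BrZnCH2CO2Et (THF, 50 °C) gives the 8-ene ester F3. Hydroboration and oxidation (BH3·SMe2, THF, 0 °C; then NaBO3·4H2O) add H-9 and the C8 hydroxyl to the same face, giving the 8-hydroxy ester F4. Dess–Martin oxidation gives the 8-ketone F5, and non-basic methylenation (Zn, CH2Br2, TiCl4, THF–CH2Cl2, 0 °C), which should not epimerise C9, returns to the route at 17.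

Further compounds
F1 | step 6 | racemic cis-fused adduct (9 together with its enantiomer) | C1CC[C@H]2[C@](C)(CCC(O[Si](C(C)C)(C(C)C)C(C)C)=C2C(=O)OC)C1=O.C1CC[C@@H]2[C@@](C)(CCC(O[Si](C(C)C)(C(C)C)C(C)C)=C2C(=O)OC)C1=O
F2 | step 10 | C9 enol triflate of 9 (C8=C9) | C1CC[C@H]2[C@](C)(CCC(O[Si](C(C)C)(C(C)C)C(C)C)=C2C(=O)OC)C(OS(=O)(=O)C(F)(F)F)=1
F3 | step 10 | 8-ene ester (CH2CO2Et on C9, C8=C9) | C1CC[C@H]2[C@](C)(CCC(O[Si](C(C)C)(C(C)C)C(C)C)=C2C(=O)OC)C(CC(=O)OCC)=1
F4 | step 10 | 8-hydroxy ester (8-OH and H-9 both α) | O[C@@H]1CC[C@H]2[C@](C)(CCC(O[Si](C(C)C)(C(C)C)C(C)C)=C2C(=O)OC)[C@H]1CC(=O)OCC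
F5 | step 10 | 8-ketone (H-9 α, CH2CO2Et β) | O=C1CC[C@H]2[C@](C)(CCC(O[Si](C(C)C)(C(C)C)C(C)C)=C2C(=O)OC)[C@H]1CC(=O)OCC
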